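Readings and results are simulated with constants of no real substance; scatter was added.

Wednesday's charge of J is 2.21 times Friday's, yet its last reading of D, as a fraction of the charge, stands 0.6 percentage points above Friday's.

| setting | Friday's | Wednesday's | flask |
|---|---|---|---|
| J | 0.034 M | 0.075 M | 0.050 M |
| Z | 10 mM (held) | 10 mM (held) | 10 mM (held) |
| remark | run made earlier | run made earlier |  |
| time |  |  | 4.0 h |

| run | time / h | D / % |
|---|---|---|
| Friday's | 0.500 | 28.6 |
| Friday's | 1.00 | 41.6 |
| Friday's | 1.50 | 47.9 |
| Friday's | 2.00 | 50.3 |
| Friday's | 2.50 | 51.4 |
| Friday's | 3.00 | 51.1 |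
| Wednesday's | 0.250 | 16.5 |
| Wednesday's | 0.417 | 23.9 |
| Wednesday's | 0.667 | 32.4 |
| Wednesday's | 1.33 | 45.5 |
| Wednesday's | 2.00 | 50.4 |
| Wednesday's | 3.00 | 51.7 |

(readings scatter by 0.5 percentage points)

- what was read earlier has a scatter of 0.5 percentage points, one standard deviation
- at the start none of Z is in solution

* the D standing at 4.0 h, as a percentage of the J charged
* the change that raises the amount of D at 4.0 h, in percent of the J charged most ("none" if none brings more than 2 percentage points) (north / north-west / none)
* amount of D at 4.0 h, in percent of the J charged, after north

- north: doubling the transfer coefficient of Z, all else as stated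
- north-west: doubling the saturation concentration of Z, all else as stated

What do you follow? One molecule of J, and its chance of standing as D late in a run. Friday's last two readings and Wednesday's last average 51.4%: that is the keep, the fraction of the charge standing as D on the plateau.

Does the charge move it? Those readings spread over 0.6 points against a scatter of 0.5 points, and the flask's charge lies between the two, so I carry the keep over unchanged.

How fast is the rise? Friday's first reading puts D's rise towards the keep at 1.63 h⁻¹, a pseudo-first-order constant, and that gives 45.5% for Wednesday's reading of 45.5% at 1.33 h.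

So the flask at 4.0 h? I say 51.3%, with 0.077 points of rise remaining.

But where is the other 48.6%? I can't say. D alone was read.

And the changes? North doubles the transfer coefficient of Z; if that speeds the rise, my reckoning has 0.077 points left to gain, less than the margin of 2 points, so I expect no use from north. North-west doubles the saturation concentration of Z, but both runs held it at 10 mM, so north-west is a bet, and I bet on none.

The forecast parts from me on the choice: 51.5% (range 50.8% to 52.2%), 51.5% after north, and north-west, since “Doubling saturation would then lift D to about 68%”.

The flask gives 50.0%, and 49.7% after north; north moves it by −0.24 points and north-west by −7.4 points, so the choice is none.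

    J + Q → D (k = 2.40 L mol⁻¹ min⁻¹)
    Z ⇌ Q, rate k2*(csat - [Q]) (kL = 0.970 min⁻¹)
    Q + D → L (k = 0.130 L mol⁻¹ min⁻¹)
    2 Q → E (k = 1.90 L mol⁻¹ min⁻¹)
    D ⇌ X (K = 0.730, k = 0.110 min⁻¹)

The flask stands 1.4 points below the keep, at 0.973 of it, while L went from 5.34% at 2.00 h to 13.0% at 4.00 h. Read at 1.0 h, the same flask holds 41.7% D, where the keep and its rise give 41.3%.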